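Ring A (C1 butyryl-bearing, C6 carbonyl) is not aromatic: C3 is a quaternary gem-dimethyl carbon between the enol carbons C2 and C4, and C5 carries the CH2 bridge to ring B. It is therefore closed as an aliphatic cyclohexane-1,3,5-trione by an intramolecular Claisen (Dieckmann) condensation forming the C4–C5 bond. In one operation base converts an open-chain methyl 2,2-dimethyl-3,5-dioxoheptanoate, bearing the 2,4-dihydroxy-3,6-dimethylphenyl ring on C7, into the bridged two-ring core; quaternary centre and bridge are already in the chain. The precursor arises from a dihydrocoumarin opened by a ketone enolate; double Friedel–Crafts butyrylation completes the target.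

Key step: step 3

Remark on the chemistry: 7, 8 and 10 are drawn as single tautomers. 7 may sit partly as its ring-chain hemiketal (a 2-hydroxychroman), which reopens under base. Ring B positions are primed: C1' carries the bridge, C2' and C4' the hydroxyls, C3' and C6' the methyls, and C5' is the free carbon that is butyrylated last. The phenols are left unprotected, so the base in steps 2 and 3 is used in excess.

Step 1
Reactants: 1 2,5-dimethylbenzene-1,3-diol (2,5-dimethylresorcinol); 2 acrylic acid
Product: 4 7-hydroxy-5,8-dimethyl-3,4-dihydro-2H-chromen-2-one, via 3-(2,4-dihydroxy-3,6-dimethylphenyl)propanoic acid 3 (not isolated)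
Conditions: 2 (1.1 equiv), Amberlyst 15 (sulfonic acid resin), toluene, reflux, Dean–Stark
Reagents that add atoms: acrylic acid (2), C=CC(=O)O
Why: Acid-catalysed Friedel–Crafts conjugate addition (hydroarylation) of the arene to protonated acrylic acid occurs at C4 of 1, one of two symmetry-equivalent free positions that are ortho and para to the hydroxyls, and the resulting acid lactonises onto the adjacent phenol while water is removed azeotropically, a known route from resorcinols to 7-hydroxydihydrocoumarins.

Step 2
Reactants: 4 7-hydroxy-5,8-dimethyl-3,4-dihydro-2H-chromen-2-one; 5 methyl 2,2-dimethyl-3-oxobutanoate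
Product: 7 methyl 7-(2,4-dihydroxy-3,6-dimethylphenyl)-2,2-dimethyl-3,5-dioxoheptanoate, via lithium enolate 6 (not isolated)
Conditions: 5 (3.4 equiv), LiN(iPr)2 (LDA, commercial solution, 3.3 equiv), THF, −78 °C; then 4 in THF, −78 → −20 °C; AcOH quench at −78 °C, then water; crude 7 used directly
Reagents that add atoms: methyl 2,2-dimethyl-3-oxobutanoate (5), COC(=O)C(C)(C)C(C)=O
Why: Crossed Claisen acylation of a ketone enolate by an aryl-ester-type lactone: 5 can only enolise at its acetyl methyl group because C2 is quaternary, the lactone carbonyl is a reactive acyl donor whose phenoxide leaving group stays in the molecule, the first equivalent of 6 merely converts the 7-OH into its phenoxide and a further one deprotonates the new 1,3-diketone and so prevents over-addition, and the mild acetic acid quench avoids dehydration of the hemiketal tautomer of 7.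

Step 3
Reactants: 7 methyl 7-(2,4-dihydroxy-3,6-dimethylphenyl)-2,2-dimethyl-3,5-dioxoheptanoate
Product: 8 2-[(2,4-dihydroxy-3,6-dimethylphenyl)methyl]-3,5-dihydroxy-4,4-dimethylcyclohexa-2,5-dien-1-one
Conditions: KOtBu (7 equiv), THF–tBuOH, argon, 0 → 60 °C; poured into cold 1 M HCl
Reagents that add atoms: none
Why: Potassium tert-butoxide converts 7 into its bis-phenoxide diketonate and, reversibly, into the 1,3-diketone dianion carrying a carbanion at chain C6 (the future ring A C5, which bears the arylmethyl group); this carbon adds to the methyl ester carbonyl C1 (future C4) and methoxide is expelled, a Dieckmann-type intramolecular Claisen condensation whose closest known relatives are the alkoxide-mediated closure of 5-oxo esters to cyclohexane-1,3-diones and the terminal acylation of 1,3-diketone dianions by esters. Ring A closes in a 6-exo-trig mode (chain atoms C1–C6, ester C=O exocyclic to the forming ring). No stereocentre is created, the product being a fully enolised, achiral trione. The step needs regioselectivity for the less acidic terminal carbon C6 over the doubly activated C4: attack from C4 could only give a four-membered ring, the ester has no alpha hydrogen because C2 is quaternary, and O-acylation to the six-membered enol lactone is reversible under alkoxide, so all equilibria drain into the C-acylated product, which is removed as its strongly stabilised trione enolate. The quaternary C2 also rules out aromatisation to a pyrone or phenol, and the ring B phenoxides are inert spectators that only consume base. The partly protic potassium medium lets the diketonate unfold from its chelated U shape by reversible protonation at C4, while the bulky alkoxide keeps retro-Claisen cleavage low.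

Step 4
Reactants: 8 2-[(2,4-dihydroxy-3,6-dimethylphenyl)methyl]-3,5-dihydroxy-4,4-dimethylcyclohexa-2,5-dien-1-one; 9 butanoyl chloride
Product: 10 2-butanoyl-6-[(5-butanoyl-2,4-dihydroxy-3,6-dimethylphenyl)methyl]-3,5-dihydroxy-4,4-dimethylcyclohexa-2,5-dien-1-one (CNP0295128.0)
Conditions: AlCl3 (6 equiv), 9 (2.4 equiv), CH2Cl2–MeNO2, 0 °C → rt; ice/1 M HCl (K2CO3, MeOH, 0 °C, short, only if O-butyrates remain)
Reagents that add atoms: butanoyl chloride (9), CCCC(=O)Cl
Why: Twofold Friedel–Crafts acylation at the only two nucleophilic CH positions left, C1 of ring A (between C2–OH and the C6 carbonyl, the site at which filicinic-acid-type triones are known to take acyl groups) and C5' of ring B (ortho and para to the two hydroxyls); excess AlCl3 holds the hydroxyls as aluminium phenoxides and enolates so that the acyl groups end on carbon, directly or by Fries-type shift, and each new ketone is stabilised as a chelated hydrogen-bonded enol or phenol, while the low temperature spares the methylene bridge.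

Compound list
1 | 2,5-dimethylbenzene-1,3-diol (2,5-dimethylresorcinol) | Cc1cc(O)c(C)c(O)c1 | starting material
2 | acrylic acid (prop-2-enoic acid) | C=CC(=O)O | starting material
3 | 3-(2,4-dihydroxy-3,6-dimethylphenyl)propanoic acid | OC(=O)CCc1c(C)cc(O)c(C)c1O | intermediate (not isolated)
4 | 7-hydroxy-5,8-dimethyl-3,4-dihydro-2H-chromen-2-one | O=C1CCc2c(C)cc(O)c(C)c2O1 | intermediate
5 | methyl 2,2-dimethyl-3-oxobutanoate | COC(=O)C(C)(C)C(C)=O | starting material
6 | lithium 4-methoxy-3,3-dimethyl-4-oxobut-1-en-2-olate (methyl-side lithium enolate of 5) | [Li+].[O-]C(=C)C(C)(C)C(=O)OC | intermediate (not isolated)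
7 | methyl 7-(2,4-dihydroxy-3,6-dimethylphenyl)-2,2-dimethyl-3,5-dioxoheptanoate | COC(=O)C(C)(C)C(=O)CC(=O)CCc1c(C)cc(O)c(C)c1O | intermediate
8 | 2-[(2,4-dihydroxy-3,6-dimethylphenyl)methyl]-3,5-dihydroxy-4,4-dimethylcyclohexa-2,5-dien-1-one | O=C1C=C(O)C(C)(C)C(O)=C1Cc1c(C)cc(O)c(C)c1O | intermediate
9 | butanoyl chloride (butyryl chloride) | CCCC(=O)Cl | starting material
10 | 2-butanoyl-6-[(5-butanoyl-2,4-dihydroxy-3,6-dimethylphenyl)methyl]-3,5-dihydroxy-4,4-dimethylcyclohexa-2,5-dien-1-one | CCCC(=O)C1=C(O)C(C)(C)C(O)=C(Cc2c(C)c(C(=O)CCC)c(O)c(C)c2O)C1=O | target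

Total step count: 4
Longest linear sequence: 4 steps (1 → 4 → 7 → 8 → 10)

Steps most likely to fail

Step 3. The terminal carbanion may not form in useful concentration, or the chelated diketonate may not fold. Retro-Claisen fragmentation back towards lactone 4 or stalling at the O-acylated enol lactone would then take over. The fallback sets out from 1 and returns at 8, and makes the bridge intermolecularly instead of closing ring A. Mannich aminomethylation of 1 with aqueous dimethylamine and formaldehyde in ethanol should give 4-[(dimethylamino)methyl]-2,5-dimethylbenzene-1,3-diol F1. Separately, the established double C-methylation of 2,4,6-trihydroxyacetophenone (MeI, NaOMe, MeOH) gives 2-acetyl-3,5-dihydroxy-4,4-dimethylcyclohexa-2,5-dien-1-one F2. Hot aqueous HCl deacetylates it to 3,5-dihydroxy-4,4-dimethylcyclohexa-2,5-dien-1-one (filicinic acid) F3. Heating F1 with F3 in dioxane expels dimethylamine to give an ortho-quinone methide, which the trione traps by Michael addition at its C2, giving 8.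

Step 4. The strong Lewis acid may cleave or scramble the benzylic methylene bridge through a quinone-methide-type cation, cyclodehydrate the ring B ortho-hydroxyl onto a ring A carbonyl to a xanthene, or leave the hindered ring B position unacylated. The fallback sets out from 4 and returns at 10, and moves the ring B acylation to the acid-stable lactone. Friedel–Crafts butyrylation of 4 (9, AlCl3, CH2Cl2) at its only free aromatic carbon should give 6-butanoyl-7-hydroxy-5,8-dimethyl-3,4-dihydro-2H-chromen-2-one F4. Opening with enolate 6 as in step 2 gives methyl 7-(5-butanoyl-2,4-dihydroxy-3,6-dimethylphenyl)-2,2-dimethyl-3,5-dioxoheptanoate F5. The base-mediated closure of step 3 then gives 2-[(5-butanoyl-2,4-dihydroxy-3,6-dimethylphenyl)methyl]-3,5-dihydroxy-4,4-dimethylcyclohexa-2,5-dien-1-one F6. Ring A alone is finally C-butyrylated without Lewis acid, using butanoic acid, N,N'-dicyclohexylcarbodiimide and 4-(dimethylamino)pyridine in CH2Cl2 (enol ester formation, then the O-to-C acyl shift known for cyclic 1,3-diones). A brief K2CO3/MeOH treatment removes any aryl butyrate, arriving at 10.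

Step 2. Proton exchange between enolate and lactone (alpha-deprotonation and ketene-type ring opening), self-condensation of the enolate on warming, or acid-induced dehydration of the hemiketal tautomer during work-up may erode the acylation. The fallback sets out from 1 and returns at 7, and builds the 1,3-diketone from the other side. Acid-catalysed hydroarylation of but-3-en-2-one by 1 (sulfonic acid resin, toluene) should give 4-(2,4-dihydroxy-3,6-dimethylphenyl)butan-2-one F7, in equilibrium with its cyclic hemiketal. Crossed Claisen condensation of its methyl-side enolate (NaH, THF, reflux) with the non-enolisable dimethyl 2,2-dimethylpropanedioate then gives 7, which under excess base may run on to 8.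

Further compounds
F1 | step 3 | 4-[(dimethylamino)methyl]-2,5-dimethylbenzene-1,3-diol | CN(C)Cc1c(C)cc(O)c(C)c1O
F2 | step 3 | 2-acetyl-3,5-dihydroxy-4,4-dimethylcyclohexa-2,5-dien-1-one | CC(=O)C1=C(O)C(C)(C)C(O)=CC1=O
F3 | step 3 | 3,5-dihydroxy-4,4-dimethylcyclohexa-2,5-dien-1-one (filicinic acid) | CC1(C)C(O)=CC(=O)C=C1O
F4 | step 4 | 6-butanoyl-7-hydroxy-5,8-dimethyl-3,4-dihydro-2H-chromen-2-one | CCCC(=O)c1c(C)c2CCC(=O)Oc2c(C)c1O
F5 | step 4 | methyl 7-(5-butanoyl-2,4-dihydroxy-3,6-dimethylphenyl)-2,2-dimethyl-3,5-dioxoheptanoate | COC(=O)C(C)(C)C(=O)CC(=O)CCc1c(C)c(C(=O)CCC)c(O)c(C)c1O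
F6 | step 4 | 2-[(5-butanoyl-2,4-dihydroxy-3,6-dimethylphenyl)methyl]-3,5-dihydroxy-4,4-dimethylcyclohexa-2,5-dien-1-one | O=C1C=C(O)C(C)(C)C(O)=C1Cc1c(C)c(C(=O)CCC)c(O)c(C)c1O
F7 | step 2 | 4-(2,4-dihydroxy-3,6-dimethylphenyl)butan-2-one | CC(=O)CCc1c(C)cc(O)c(C)c1O
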